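If you count turnovers per charged G rather than percent of Z, this flask becomes a question of pace and elapsed time.

all flasks: G 4.7 mol%

|  | Z | remark | time |
|---|---|---|---|
| amber | 0.070 M | run made earlier |  |
| ochre | 0.11 M | run made earlier |  |
| flask | 0.050 M |  | 25 min |

| run | time / min | Q / % | Z / % |
|---|---|---|---|
| amber | 2.50 | 5.3 | 94.4 |
| amber | 4.00 | 7.7 | 89.2 |
| amber | 6.00 | 13.9 | 85.6 |
| amber | 10.0 | 22.0 | 77.2 |
| amber | 20.0 | 38.8 | 60.7 |
| amber | 30.0 | 53.0 | 46.2 |
| ochre | 2.50 | 8.3 | 90.8 |
| ochre | 4.00 | 12.0 | 87.6 |
| ochre | 6.00 | 16.8 | 83.1 |
| ochre | 10.0 | 29.9 | 70.1 |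
| ochre | 20.0 | 49.7 | 49.3 |
| ochre | 30.0 | 63.5 | 35.9 |

(standard deviation of a reading: 1 percentage point)

1. amount of Q in the flask at 25 min, in percent of the Z charged
2. amount of Z in the flask at 25 min, in percent of the Z charged

- the numbers in the tables scatter with a standard deviation of 1 percentage point
- steps under discussion: 2 G <-> X; Z + G -> G + Q

Both runs read as pseudo-first-order decay of Z. Divide that rate constant by the loading and you have the turnover frequency of a charged G at the full charge of Z. Amber's last reading gives 0.548 min⁻¹, and ochre's gives 0.727 min⁻¹.

Now turn the settings one by one. Shortening amber to 25 min at amber's pace leaves Z at 52.5%. The loading is the same in this flask as in both runs, so it changes nothing directly. Diluting does matter: ochre, with the higher c(Z) and so the higher catalyst concentration, turns faster than amber. The two readings give an apparent order of 0.625, below 1. By my reckoning, the flask's turnover frequency is therefore 0.444 min⁻¹. Over 25 min, that leaves Z at 59.4% and makes Q 40.6%, which is 8.64 turnovers of the 21.3 that the charge of Z allows.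

The forecast gives Q 39.3% and Z 60.7%, leaving more Z than my reckoning. Its grounds are “active monomer G in fast partial equilibrium with inactive dimer X”.

    2 G ⇌ X, settled at all times (K = 140 M⁻¹)
    Z + G → G + Q (k = 0.200 M⁻¹ s⁻¹)

The flask gives Q 38.4% and Z 61.6%, so the forecast's Q stands 0.90 percentage points above the flask's. Starting from amber's last state without scatter, Z 47.3%, changing the time by itself gives 53.6%, changing the dilution by itself gives 55.9%, and changing both gives 61.6%. Counted as turnovers, the flask has made 8.18 per charged G, against my 8.64.

Left until 40 min, my turnover frequency gives Z 43.4%, Q 56.6%. The computed neighbour holds Z 46.0%, Q 54.0%.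

All runs were computed for substances that don't exist; the scatter is artificial.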